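**Retrosynthetic overview**

- The target is a longipinene: a bicyclo[3.1.1]heptenone whose cyclobutane is bridged 1,3 by a four-carbon chain (seven-membered ring). Both esters are disconnected first, then C8–C9 of the seven-membered ring, by an intramolecular aldol–Tishchenko retron (1,3-anti diol monoester ⇒ keto aldehyde + angelaldehyde).
- Enabling feature: the cyclobutane (C4, C5, C11, C10) holds the C10 formyl group (C9) and the C5–C(CH3)2–CO–CH3 arm (C6–C7–C8) cis-1,3 on the face away from the enone bridge. C6 and C10 are quaternary, so only C8 can enolize and only C9 is the acceptor.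
- C5–C6 comes from a temporary lactone ring: an isobutyrate on O9 delivers its enolate to a C5 cyclobutanone, the tertiary hydroxyl is removed, and methyllithium opens the lactone (C8).
- The bicyclo[3.1.1]heptanone comes from an intramolecular vinylketene–alkene [2+2] cycloaddition of an acyclic dienoic acid. A temporary C1 silyloxy stereocenter (catalytic asymmetric vinylogous aldol) fixes the absolute configuration and is finally oxidized to the enone carbonyl.
- Ring order: cyclobutane and six-membered ring together ([2+2]) → temporary lactone → seven-membered carbocycle (key step) → second ester → enone.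

Key step: step 13

Remark on locants: longipinane numbering is used for all cyclic compounds. C1 is the enone carbonyl; C2=C3, with C3 carrying the vinylic methyl; C4 and C11 are the cyclobutane CH atoms bonded to C3 and C1; C5 is the cyclobutane CH bonded to C6; C10 is the cyclobutane carbon carrying CH3 and C9; C6 is C(CH3)2; C7 is CH–O(epoxy ester); C8 is CH2; C9 is CH–O(angelate).

Remark (assumption): the sense of induction of the chiral catalysts in steps 4 and 13 on these new substrates is not secure from analogy; the antipode that gives the drawn configuration is meant, and the other antipode is equally available.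

**Route**

Step 1
Reactants: 1 3-methylbut-2-enal diethyl acetal
Product: 2 (E)-4,4-diethoxy-2-methylbut-2-en-1-ol
Conditions: SeO2 (0.3 equiv), anhydrous t-BuOOH (3 equiv), CH2Cl2, 0 → 23 °C
Reagents that add atoms: tert-butyl hydroperoxide CC(C)(C)OO (oxygen atom, relayed by SeO2)
Why: Riley allylic oxidation in its catalytic form, in which the ene reaction and [2,3]-sigmatropic shift of SeO2 functionalize the methyl group trans to the acetal-bearing carbon of the trisubstituted alkene and return the E allylic alcohol; no stereocenter is formed.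

Step 2
Reactants: 2 (E)-4,4-diethoxy-2-methylbut-2-en-1-ol; 3 2-methylpropanoyl chloride
Product: 5 (E)-2-methyl-4-oxobut-2-en-1-yl 2-methylpropanoate, via ester acetal 4 (not isolated)
Conditions: pyridine, 4-(dimethylamino)pyridine (cat.), CH2Cl2, 0 °C; then 1 M HCl, THF, 23 °C
Reagents that add atoms: water O
Why: Acylation of the primary allylic alcohol by the acid chloride followed by acid-catalysed hydrolysis of the allylic acetal, which leaves the ester and the E enal untouched; no stereocenter is formed.

Step 3
Reactants: 6 tert-butyl 3-methylbut-2-enoate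
Product: 7 tert-butyl[(1-tert-butoxy-3-methylbuta-1,3-dien-1-yl)oxy]dimethylsilane
Conditions: LiN(i-Pr)2, THF, −78 °C; t-BuMe2SiCl, DMPU, −78 → 23 °C
Reagents that add atoms: tert-butyldimethylsilyl chloride CC(C)(C)[Si](C)(C)Cl
Why: Kinetic γ-deprotonation of the β,β-dimethyl enoate gives the lithium dienolate, which is silylated on oxygen (silyl dienol ether formation); no stereocenter is formed.

Step 4
Reactants: 5 (E)-2-methyl-4-oxobut-2-en-1-yl 2-methylpropanoate; 7 silyl dienol ether
Product: 8 tert-butyl (2E,5S,6E)-5-hydroxy-3,7-dimethyl-8-(2-methylpropanoyloxy)octa-2,6-dienoate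
Conditions: SiCl4 (1.1 equiv), (S,S)-bis(phosphoramide) [(S)-C20H12(NMe)2P(O)N(Me)]2(CH2)5 (binaphthyldiamine-derived, 5 mol%), i-Pr2NEt (cat.), CH2Cl2, −78 °C; aq. NaHCO3
Reagents that add atoms: none
Why: Catalytic enantioselective vinylogous Mukaiyama aldol addition (Lewis-base-activated SiCl4), in which the dienol ether attacks through its γ-carbon at the aldehyde carbon of the enal and the chiral phosphoramide-bound silicon cation shields one aldehyde face, so that the (5S)-carbinol (the later C1) is set by catalyst control and the 2E enoate is formed.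

Step 5
Reactants: 8 tert-butyl (2E,5S,6E)-5-hydroxy-3,7-dimethyl-8-(2-methylpropanoyloxy)octa-2,6-dienoate
Product: 10 (2E,5S,6E)-5-(tert-butyldimethylsilyloxy)-3,7-dimethyl-8-(2-methylpropanoyloxy)octa-2,6-dienoic acid, via silyl ester 9 (not isolated)
Conditions: t-BuMe2SiOTf (3 equiv), 2,6-lutidine, CH2Cl2, 0 → 23 °C; then AcOH, THF/H2O
Reagents that add atoms: tert-butyldimethylsilyl trifluoromethanesulfonate CC(C)(C)[Si](C)(C)OS(=O)(=O)C(F)(F)F
Why: The silyl triflate converts the secondary alcohol into its silyl ether and the tert-butyl ester into a silyl ester with loss of isobutene (silyl triflate cleavage of tert-butyl esters), and only the labile silyl ester is hydrolysed by mild aqueous acid; the stereocenter is untouched.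

Step 6
Reactants: 10 (2E,5S,6E)-5-(tert-butyldimethylsilyloxy)-3,7-dimethyl-8-(2-methylpropanoyloxy)octa-2,6-dienoic acid
Product: 13 bicyclo[3.1.1]heptan-6-one with C5 ketone and C1 silyl ether and C3 methylidene and C10 methyl and C9 isobutyrate, via acid chloride 11 (not isolated), via vinylketene 12 (not isolated)
Conditions: 1-chloro-N,N,2-trimethylprop-1-en-1-amine, CH2Cl2, 0 °C; then slow addition to Et3N, toluene, 110 °C, high dilution
Reagents that add atoms: none
Why: Intramolecular [2+2] cycloaddition of a vinylketene (1,4-dehydrochlorination of the enoyl chloride) with the trisubstituted alkene, a known entry to bicyclo[3.1.1]heptan-6-ones, in which the ketene carbonyl carbon bonds to the less substituted alkene carbon (C11), the E alkene geometry is retained so that the C10 methyl is syn to the three-carbon bridge and C9 points to the carbonyl bridge, and the C1 silyloxy stereocenter fixes the alkene face by allylic 1,3-strain (its hydrogen eclipses the alkene, the tether lies on the attacked face, the silyloxy group points away from the C10 methyl), which sets C4, C10 and C11 in the absolute sense of the target.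

Step 7
Reactants: 13 bicyclo[3.1.1]heptan-6-one
Product: 15 xanthate of the bridged aldol lactone, via potassium alkoxide 14 (not isolated)
Conditions: KN(SiMe3)2, THF, −78 °C; CS2, −78 → −20 °C; MeI, → 0 °C
Reagents that add atoms: carbon disulfide S=C=S; iodomethane CI
Why: Intramolecular aldol addition of the isobutyrate enolate (the only enolizable position, since both α-carbons of the cyclobutanone are bridgeheads) to the strained ketone closes a temporary seven-membered lactone and forms C5–C6 from the C10 side, the only side the tether can reach, which sets C5; the tertiary alkoxide is trapped as its S-methyl xanthate, which has no β-hydrogen available for syn-elimination.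

Step 8
Reactants: 15 xanthate of the bridged aldol lactone
Product: 16 bridged lactone with C5–H
Conditions: Bu3SnH, azobisisobutyronitrile (cat.), toluene, 100 °C
Reagents that add atoms: none
Why: Barton–McCombie deoxygenation, in which the tertiary cyclobutyl radical is held in the bridged lactone so that hydrogen can only be delivered to the face of the three-carbon bridge and C6 stays on the C10 side.

Step 9
Reactants: 16 bridged lactone
Product: 17 hydroxy ketone with C9 alcohol and C7 methyl ketone
Conditions: MeLi (1.1 equiv), THF, −78 °C; aq. NH4Cl at −78 °C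
Reagents that add atoms: methyllithium [Li]C
Why: Addition of one equivalent of an organolithium to a lactone without α-hydrogen gives a lithium hemiketal that is stable at low temperature and collapses to the methyl ketone only on work-up, which introduces C8; no stereocenter is formed.

Step 10
Reactants: 17 hydroxy ketone
Product: 18 keto aldehyde with C9 aldehyde and C7 methyl ketone
Conditions: 1,1,1-triacetoxy-1,1-dihydro-1,2-benziodoxol-3(1H)-one, NaHCO3, CH2Cl2, 0 → 23 °C
Reagents that add atoms: none
Why: Dess–Martin oxidation of the neopentyl primary alcohol gives an aldehyde that cannot enolize because C10 is quaternary; no stereocenter is affected.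

Step 11
Reactants: 19 angelic acid
Product: 20 (Z)-2-methylbut-2-en-1-ol
Conditions: LiAlH4, Et2O, 0 °C
Reagents that add atoms: none
Why: Hydride reduction of the carboxylic acid with LiAlH4 gives the allylic alcohol and leaves the trisubstituted Z alkene unchanged.

Step 12
Reactants: 20 (Z)-2-methylbut-2-en-1-ol
Product: 21 (Z)-2-methylbut-2-enal
Conditions: 1,1,1-triacetoxy-1,1-dihydro-1,2-benziodoxol-3(1H)-one, NaHCO3, CH2Cl2, 0 °C; solution used at once
Reagents that add atoms: none
Why: Buffered Dess–Martin oxidation at low temperature gives the Z enal without the acid or base that would isomerize it to the E isomer.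

Step 13
Reactants: 18 keto aldehyde; 21 (Z)-2-methylbut-2-enal
Product: 23 tricyclic 9-angelate 7-alcohol with C1 silyl ether and C3 methylidene, via aldol 22 (not isolated)
Conditions: 21 (4 equiv), LaLi3[(S)-1,1'-binaphthalene-2,2'-diolate]3 (10 mol%, trivalent lanthanum), LiOTf (10 mol%), THF, −20 → 23 °C
Reagents that add atoms: none
Why: Proposed new method: LaLi3[(S)-1,1'-binaphthalene-2,2'-diolate]3, a Brønsted-basic Lewis acid, enolizes the C7 methyl ketone at C8, the enolate adds to the C9 aldehyde to give aldol 22 (held on the catalyst as its alkoxide, the metal being returned on turnover), this alkoxide forms a hemiacetal with 21, and the hemiacetal delivers hydride to C7 through a six-membered metal-bridged transition state, so that one catalytic operation forms C8–C9, reduces C7 and places the angelate on O9 with every atom of 18 and 21 kept in the product. The closest known reaction type is the direct catalytic asymmetric aldol–Tishchenko reaction of ketones with aldehydes under this heterobimetallic catalyst, together with the Evans–Tishchenko reduction of β-hydroxy ketones; new here is that the aldol part is intramolecular and the hydride donor is a second, conjugated aldehyde. The only ring closed is the seven-membered carbocycle, by a 7-(enolendo)-exo-trig aldol addition. C9 is set by the catalyst, because the aldol step is reversible, the two C9 epimers of 22 interconvert by retro-aldol, and the irreversible hydride transfer inside the chiral complex consumes one of them (dynamic kinetic resolution), whereas C7 is set by C9 through the intramolecular hydride delivery, which can only give the 1,3-anti (trans) diol monoester. The step needs a single enolate and a single acceptor in the substrate and cyclization ahead of intermolecular aldol addition to 21, which is secured because C6 and C10 are quaternary (only C8 can be deprotonated, the C9 aldehyde cannot enolize) and because the cyclobutane holds both arms cis-1,3 within bonding distance. Reagent control is unavoidable, since the two faces of the C9 carbonyl differ only through the remote three-carbon bridge.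

Step 14
Reactants: 24 (E)-2-methylbut-2-en-1-ol
Product: 25 [(2R,3R)-2,3-dimethyloxiran-2-yl]methanol
Conditions: Ti(O-i-Pr)4 (cat.), D-(−)-diethyl tartrate (cat.), t-BuOOH, 4 Å molecular sieves, CH2Cl2, −20 °C
Reagents that add atoms: tert-butyl hydroperoxide CC(C)(C)OO
Why: Sharpless asymmetric epoxidation of the E allylic alcohol, in which the D-(−)-tartrate ligand selects the face that gives the (2R,3R)-epoxy alcohol and the E geometry fixes the cis relation of the two methyl groups.

Step 15
Reactants: 25 [(2R,3R)-2,3-dimethyloxiran-2-yl]methanol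
Product: 26 (2S,3R)-2,3-dimethyloxirane-2-carboxylic acid
Conditions: RuCl3·xH2O (cat.), NaIO4, CCl4/MeCN/H2O, 23 °C
Reagents that add atoms: water O (second carboxyl oxygen, by way of the aldehyde hydrate; NaIO4 is the terminal oxidant)
Why: RuO4-catalysed oxidation of the primary alcohol to the carboxylic acid leaves the epoxide and both stereocenters untouched; the C2 descriptor changes to S only through the change of priorities.

Step 16
Reactants: 23 tricyclic 9-angelate 7-alcohol; 26 (2S,3R)-2,3-dimethyloxirane-2-carboxylic acid
Product: 28 tricyclic 9-angelate 7-epoxy ester with C1 silyl ether and C3 methylidene, via mixed anhydride 27 (not isolated)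
Conditions: 26, 2,4,6-trichlorobenzoyl chloride, Et3N, THF, 0 → 23 °C; then 23, 4-(dimethylamino)pyridine, toluene, 50 °C
Reagents that add atoms: none
Why: Yamaguchi esterification, in which the mixed 2,4,6-trichlorobenzoic anhydride transfers the hindered epoxy acyl group to the C7 alcohol under nucleophilic catalysis; the trans relation of O7 and O9 on the rigid ring prevents migration of the angelate, and no stereocenter is touched.

Step 17
Reactants: 28 tricyclic 9-angelate 7-epoxy ester
Product: 29 tricyclic diester with C1 alcohol and C3 methylidene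
Conditions: HF·pyridine, pyridine, THF, 0 → 23 °C
Reagents that add atoms: none
Why: Fluoride-mediated cleavage of the secondary silyl ether under buffered, non-basic conditions spares both esters and the glycidic epoxide.

Step 18
Reactants: 29 tricyclic diester with C1 alcohol
Product: 31 CNP0149458.1, via deconjugated enone 30 (not isolated)
Conditions: 1,1,1-triacetoxy-1,1-dihydro-1,2-benziodoxol-3(1H)-one, NaHCO3, CH2Cl2, 0 °C; then DBU (0.2 equiv), 0 → 23 °C
Reagents that add atoms: none
Why: Dess–Martin oxidation of the C1 alcohol erases the relay stereocenter, and amine-base isomerization of the β,γ-unsaturated ketone (deprotonation at the doubly activated C2, reprotonation at the exocyclic carbon) moves the alkene into conjugation and creates the C3 methyl; the adjacent stereocenters C4 and C11 are bridgeheads and cannot epimerize.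

**Compound list**

1 | 3-methylbut-2-enal diethyl acetal (1,1-diethoxy-3-methylbut-2-ene) | CC(C)=CC(OCC)OCC | starting material
2 | (E)-4,4-diethoxy-2-methylbut-2-en-1-ol | OC/C(C)=C/C(OCC)OCC | intermediate
3 | 2-methylpropanoyl chloride (isobutyryl chloride) | CC(C)C(Cl)=O | starting material
4 | (E)-4,4-diethoxy-2-methylbut-2-en-1-yl 2-methylpropanoate | CCOC(OCC)/C=C(\C)COC(=O)C(C)C | intermediate
5 | (E)-2-methyl-4-oxobut-2-en-1-yl 2-methylpropanoate | O=C/C=C(\C)COC(=O)C(C)C | intermediate
6 | tert-butyl 3-methylbut-2-enoate | CC(C)=CC(=O)OC(C)(C)C | starting material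
7 | tert-butyl[(1-tert-butoxy-3-methylbuta-1,3-dien-1-yl)oxy]dimethylsilane (ketene acetal geometry immaterial) | C=C(C)C=C(OC(C)(C)C)O[Si](C)(C)C(C)(C)C | intermediate
8 | tert-butyl (2E,5S,6E)-5-hydroxy-3,7-dimethyl-8-(2-methylpropanoyloxy)octa-2,6-dienoate | CC(C)(C)OC(=O)/C=C(\C)C[C@H](O)/C=C(\C)COC(=O)C(C)C | intermediate
9 | tert-butyldimethylsilyl (2E,5S,6E)-5-(tert-butyldimethylsilyloxy)-3,7-dimethyl-8-(2-methylpropanoyloxy)octa-2,6-dienoate | CC(C)(C)[Si](C)(C)OC(=O)/C=C(\C)C[C@H](O[Si](C)(C)C(C)(C)C)/C=C(\C)COC(=O)C(C)C | intermediate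
10 | (2E,5S,6E)-5-(tert-butyldimethylsilyloxy)-3,7-dimethyl-8-(2-methylpropanoyloxy)octa-2,6-dienoic acid | OC(=O)/C=C(\C)C[C@H](O[Si](C)(C)C(C)(C)C)/C=C(\C)COC(=O)C(C)C | intermediate
11 | (2E,5S,6E)-5-(tert-butyldimethylsilyloxy)-3,7-dimethyl-8-(2-methylpropanoyloxy)octa-2,6-dienoyl chloride | ClC(=O)/C=C(\C)C[C@H](O[Si](C)(C)C(C)(C)C)/C=C(\C)COC(=O)C(C)C | intermediate
12 | vinylketene, (5S,6E)-5-(tert-butyldimethylsilyloxy)-7-methyl-3-methylidene-8-(2-methylpropanoyloxy)octa-1,6-dien-1-one | O=C=CC(=C)C[C@H](O[Si](C)(C)C(C)(C)C)/C=C(\C)COC(=O)C(C)C | intermediate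
13 | [2-(tert-butyldimethylsilyloxy)-7-methyl-4-methylidene-6-oxobicyclo[3.1.1]heptan-7-yl]methyl 2-methylpropanoate; 7-methyl syn to the three-carbon bridge, silyloxy group on the side of the C6 carbonyl (longipinane locants: C5 ketone, C1 silyl ether, C3 methylidene, C9 ester) | O=C1[C@H]2[C@@H](O[Si](C)(C)C(C)(C)C)CC(=C)[C@@H]1[C@@]2(C)COC(=O)C(C)C | intermediate
14 | potassium alkoxide of the bridged aldol lactone (ring O9–C7(=O)–C6(CH3)2–C5; C5–O on the face of the three-carbon bridge) | O=C1C(C)(C)[C@]2([O-])[C@H]3[C@@H](O[Si](C)(C)C(C)(C)C)CC(=C)[C@@H]2[C@@]3(C)CO1.[K+] | intermediate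
15 | O-(C5) S-methyl xanthate of the bridged aldol lactone | O=C1C(C)(C)[C@]2(OC(=S)SC)[C@H]3[C@@H](O[Si](C)(C)C(C)(C)C)CC(=C)[C@@H]2[C@@]3(C)CO1 | intermediate
16 | bridged seven-membered lactone O9–C7(=O)–C6(CH3)2–C5H, with C5–H on the face of the three-carbon bridge, C1 silyl ether, C3 methylidene | O=C1C(C)(C)[C@@H]2[C@H]3[C@@H](O[Si](C)(C)C(C)(C)C)CC(=C)[C@@H]2[C@@]3(C)CO1 | intermediate
17 | hydroxy ketone: C10–CH2OH (C9) and C5–C(CH3)2–CO–CH3 (C6–C8) cis on the cyclobutane, C1 silyl ether, C3 methylidene | CC(=O)C(C)(C)[C@@H]1[C@H]2[C@@H](O[Si](C)(C)C(C)(C)C)CC(=C)[C@@H]1[C@@]2(C)CO | intermediate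
18 | keto aldehyde: C10–CHO (C9) and C5–C(CH3)2–CO–CH3 (C6–C8) cis on the cyclobutane, C1 silyl ether, C3 methylidene | CC(=O)C(C)(C)[C@@H]1[C@H]2[C@@H](O[Si](C)(C)C(C)(C)C)CC(=C)[C@@H]1[C@@]2(C)C=O | intermediate
19 | angelic acid, (Z)-2-methylbut-2-enoic acid | C/C=C(/C)C(=O)O | starting material
20 | (Z)-2-methylbut-2-en-1-ol | C/C=C(/C)CO | intermediate
21 | (Z)-2-methylbut-2-enal (angelaldehyde) | C/C=C(/C)C=O | intermediate
22 | C9 aldol, 9-hydroxy-1-(tert-butyldimethylsilyloxy)-3-methylidene longipinan-7-one (seven-membered ring closed; present in the flask as the β-hydroxy ketone and as its catalyst-bound alkoxide, written in the neutral form) | O[C@@H]1CC(=O)C(C)(C)[C@@H]2[C@H]3[C@@H](O[Si](C)(C)C(C)(C)C)CC(=C)[C@@H]2[C@]31C | intermediate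
23 | 9-[(Z)-2-methylbut-2-enoyloxy]-7-hydroxy-1-(tert-butyldimethylsilyloxy)-3-methylidene longipinane; O7 and O9 trans | C/C=C(/C)C(=O)O[C@@H]1C[C@@H](O)C(C)(C)[C@@H]2[C@H]3[C@@H](O[Si](C)(C)C(C)(C)C)CC(=C)[C@@H]2[C@]31C | intermediate
24 | (E)-2-methylbut-2-en-1-ol | C/C=C(\C)CO | starting material
25 | [(2R,3R)-2,3-dimethyloxiran-2-yl]methanol | OC[C@@]1(C)O[C@@H]1C | intermediate
26 | (2S,3R)-2,3-dimethyloxirane-2-carboxylic acid (methyl groups cis) | OC(=O)[C@@]1(C)O[C@@H]1C | intermediate
27 | (2S,3R)-2,3-dimethyloxirane-2-carboxylic 2,4,6-trichlorobenzoic anhydride | O=C(OC(=O)[C@@]1(C)O[C@@H]1C)c2c(Cl)cc(Cl)cc2Cl | intermediate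
28 | 9-[(Z)-2-methylbut-2-enoyloxy]-7-[(2S,3R)-2,3-dimethyloxirane-2-carbonyloxy]-1-(tert-butyldimethylsilyloxy)-3-methylidene longipinane | C/C=C(/C)C(=O)O[C@@H]1C[C@@H](OC(=O)[C@@]2(C)O[C@@H]2C)C(C)(C)[C@@H]2[C@H]3[C@@H](O[Si](C)(C)C(C)(C)C)CC(=C)[C@@H]2[C@]31C | intermediate
29 | 9-[(Z)-2-methylbut-2-enoyloxy]-7-[(2S,3R)-2,3-dimethyloxirane-2-carbonyloxy]-3-methylidene longipinan-1-ol | C/C=C(/C)C(=O)O[C@@H]1C[C@@H](OC(=O)[C@@]2(C)O[C@@H]2C)C(C)(C)[C@@H]2[C@H]3[C@@H](O)CC(=C)[C@@H]2[C@]31C | intermediate
30 | 9-[(Z)-2-methylbut-2-enoyloxy]-7-[(2S,3R)-2,3-dimethyloxirane-2-carbonyloxy]-3-methylidene longipinan-1-one | C/C=C(/C)C(=O)O[C@@H]1C[C@@H](OC(=O)[C@@]2(C)O[C@@H]2C)C(C)(C)[C@@H]2[C@H]3C(=O)CC(=C)[C@@H]2[C@]31C | intermediate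
31 | CNP0149458.1, 9-[(Z)-2-methylbut-2-enoyloxy]-7-[(2S,3R)-2,3-dimethyloxirane-2-carbonyloxy]longipin-2-en-1-one | C/C=C(/C)C(=O)O[C@@H]1C[C@@H](OC(=O)[C@@]2(C)O[C@@H]2C)C(C)(C)[C@@H]2[C@H]3C(=O)C=C(C)[C@@H]2[C@]31C | target

**Step count and risks**

Total step count: 18. Longest linear sequence: 13 steps (steps 1, 2, 4, 5, 6, 7, 8, 9, 10, 13, 16, 17, 18).

Steps most likely to fail:

Step 13 (Proposed new method). What may go wrong: LaLi3[(S)-1,1'-binaphthalene-2,2'-diolate]3 may enolize the hindered methyl ketone too slowly, the hydride transfer may fail to discriminate between the two interconverting C9 epimers of the aldol, or 21 may isomerize to the E enal under the basic catalyst. The fallback uses known chemistry only, sets out from 18 and comes back at 23; on its way compound 22 is made by a different path and isolated. Compound 18 is closed by aldol condensation (piperidinium acetate, benzene, reflux, removal of water) to the C8=C9 cycloheptenone F1. CuCl and NaO-t-Bu with (R)-1-[(S)-2-(diphenylphosphino)ferrocenyl]ethyldicyclohexylphosphine, B2pin2 and MeOH in THF then add boron to C9 under ligand control (catalytic asymmetric conjugate borylation of a cyclic enone) to give the β-boryl ketone F2. NaBO3 in THF/H2O replaces boron by hydroxyl with retention to give the β-hydroxy ketone 22 as an isolated compound. Evans–Tishchenko reduction of 22 with 21 and catalytic SmI2 (THF, −10 °C), a non-basic medium for the Z enal, should then give 23.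

Step 6. What may go wrong: the alkene carries two allylic oxygen functions and may be too electron-poor for the ketene, so that oligomerization of the vinylketene or loss of silanol competes, and facial control may erode at 110 °C. The fallback sets out from 10 and comes back at 13; it carries the C9 oxygen through the cycloaddition as a silyl ether, which makes the alkene more electron-rich. K2CO3 in MeOH removes the isobutyrate to give the hydroxy acid F3. t-BuMe2SiCl and imidazole in DMF silylate the alcohol and the acid to the silyl ester F4, which is hydrolysed in the work-up (K2CO3, aqueous MeOH) to the bis-silyl ether acid F5. 1-Chloro-N,N,2-trimethylprop-1-en-1-amine gives the acid chloride F6, and Et3N in toluene at 110 °C gives the vinylketene F7 and, by the same [2+2] cycloaddition, the bis-silyl cyclobutanone F8. HF·pyridine at 0 °C cleaves only the primary silyl ether to give the primary alcohol F9, and acylation with 3 and pyridine returns 13.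

Step 16. What may go wrong: acyl transfer between a neopentyl-type secondary alcohol and an α-quaternary acid may stall, the mixed anhydride then being attacked at its aryl carbonyl or lost by decomposition. The fallback sets out from 26 and 23 and comes back at 28; it activates the alcohol instead of relying on the acid alone. 26 is converted with cyanuric fluoride and pyridine (CH2Cl2, 0 °C) into the acyl fluoride F10. 23 is deprotonated with LiN(SiMe3)2 in THF at −78 °C to the lithium alkoxide F11, which is acylated by F10 on warming to 0 °C to give 28. The trans relation of O7 and O9 should keep the angelate from migrating to the alkoxide.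

Further compounds
F1 | step 13 | C8=C9 cycloheptenone (7-oxo, 1-silyloxy, 3-methylidene longipin-8-ene) | C1=CC(=O)C(C)(C)[C@@H]2[C@H]3[C@@H](O[Si](C)(C)C(C)(C)C)CC(=C)[C@@H]2[C@]31C
F2 | step 13 | β-boryl ketone, 9-(4,4,5,5-tetramethyl-1,3,2-dioxaborolan-2-yl)-1-silyloxy-3-methylidene longipinan-7-one | CC1(C)OB(OC1(C)C)[C@@H]1CC(=O)C(C)(C)[C@@H]2[C@H]3[C@@H](O[Si](C)(C)C(C)(C)C)CC(=C)[C@@H]2[C@]31C
F3 | step 6 | (2E,5S,6E)-5-(tert-butyldimethylsilyloxy)-8-hydroxy-3,7-dimethylocta-2,6-dienoic acid | OC(=O)/C=C(\C)C[C@H](O[Si](C)(C)C(C)(C)C)/C=C(\C)CO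
F4 | step 6 | tert-butyldimethylsilyl (2E,5S,6E)-5,8-bis(tert-butyldimethylsilyloxy)-3,7-dimethylocta-2,6-dienoate | CC(C)(C)[Si](C)(C)OC(=O)/C=C(\C)C[C@H](O[Si](C)(C)C(C)(C)C)/C=C(\C)CO[Si](C)(C)C(C)(C)C
F5 | step 6 | (2E,5S,6E)-5,8-bis(tert-butyldimethylsilyloxy)-3,7-dimethylocta-2,6-dienoic acid | OC(=O)/C=C(\C)C[C@H](O[Si](C)(C)C(C)(C)C)/C=C(\C)CO[Si](C)(C)C(C)(C)C
F6 | step 6 | (2E,5S,6E)-5,8-bis(tert-butyldimethylsilyloxy)-3,7-dimethylocta-2,6-dienoyl chloride | ClC(=O)/C=C(\C)C[C@H](O[Si](C)(C)C(C)(C)C)/C=C(\C)CO[Si](C)(C)C(C)(C)C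
F7 | step 6 | vinylketene, (5S,6E)-5,8-bis(tert-butyldimethylsilyloxy)-7-methyl-3-methylideneocta-1,6-dien-1-one | O=C=CC(=C)C[C@H](O[Si](C)(C)C(C)(C)C)/C=C(\C)CO[Si](C)(C)C(C)(C)C
F8 | step 6 | 2-(tert-butyldimethylsilyloxy)-7-[(tert-butyldimethylsilyloxy)methyl]-7-methyl-4-methylidenebicyclo[3.1.1]heptan-6-one (configuration as in 13) | O=C1[C@H]2[C@@H](O[Si](C)(C)C(C)(C)C)CC(=C)[C@@H]1[C@@]2(C)CO[Si](C)(C)C(C)(C)C
F9 | step 6 | 2-(tert-butyldimethylsilyloxy)-7-(hydroxymethyl)-7-methyl-4-methylidenebicyclo[3.1.1]heptan-6-one (configuration as in 13) | O=C1[C@H]2[C@@H](O[Si](C)(C)C(C)(C)C)CC(=C)[C@@H]1[C@@]2(C)CO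
F10 | step 16 | (2S,3R)-2,3-dimethyloxirane-2-carbonyl fluoride | O=C(F)[C@@]1(C)O[C@@H]1C
F11 | step 16 | lithium C7 alkoxide of 23 | C/C=C(/C)C(=O)O[C@@H]1C[C@@H]([O-])C(C)(C)[C@@H]2[C@H]3[C@@H](O[Si](C)(C)C(C)(C)C)CC(=C)[C@@H]2[C@]31C.[Li+]
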